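**Retrosynthetic overview**
- The strategy rests on the alkyl part of the target: an unbroken run of nineteen CH2 groups (C1 to C19 of the 20-methylhenicosyl chain) between the ester oxygen and the isopropyl end at C20, with no polar handle. The only ring is the benzene ring of the 2,3-dihydroxybenzoate.
- The two phenols are traced back to benzyl ethers, removed last by hydrogenolysis.
- The C15–C16 bond is cut into two primary alkyl radicals, each released from a carboxylic acid (as its N-hydroxyphthalimide ester) by loss of CO2: a 16-(aroyloxy)hexadecanoic acid supplies C1–C15 and 6-methylheptanoic acid supplies C16–C21 with the 20-methyl group.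
- The head ester C–O bond is cut to 2,3-bis(benzyloxy)benzoyl chloride and 16-hydroxyhexadecanoic acid; the aryl ester also protects the chain hydroxyl.
- No ring is formed; the benzene ring is bought with 2,3-dihydroxybenzoic acid.

Key step: step 7

Remark: the target has no stereocentre (C20 carries two identical methyl groups), so the achiral compound itself is the single species asked for.

**Step 1**
Reactants: 1 2,3-dihydroxybenzoic acid; 2 benzyl bromide
Product: 3 benzyl 2,3-bis(benzyloxy)benzoate
Conditions: BnBr (3.5 equiv in all), K2CO3 (4 equiv), DMF, 60 °C
Reagents that add atoms: benzyl bromide (second equivalent), BrCc1ccccc1; benzyl bromide (third equivalent), BrCc1ccccc1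
Why: Williamson-type SN2 O-alkylation of the carboxylate and of both phenoxides takes up three molecules of benzyl bromide (one entered as 2, two more as the listed equivalents), and heating should carry it to completion at the 2-OH, which is hydrogen-bonded to the carboxyl group.

**Step 2**
Reactants: 3 benzyl 2,3-bis(benzyloxy)benzoate
Product: 4 2,3-bis(benzyloxy)benzoic acid
Conditions: NaOH (aq), MeOH/THF, reflux; then HCl (aq) to pH 2
Reagents that add atoms: sodium hydroxide, [Na+].[OH-]
Why: Saponification (BAc2 ester hydrolysis) should cleave only the benzyl ester, since aryl benzyl ethers are inert to hydroxide, and acidification releases the free acid.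

**Step 3**
Reactants: 4 2,3-bis(benzyloxy)benzoic acid
Product: 5 2,3-bis(benzyloxy)benzoyl chloride
Conditions: (COCl)2 (1.5 equiv), DMF (cat.), CH2Cl2, 0 °C to rt; concentrated, stripped with toluene, used crude
Reagents that add atoms: oxalyl chloride, O=C(Cl)C(=O)Cl
Why: Acid chloride formation through the Vilsmeier-type chloroiminium species from catalytic DMF is mild enough to leave both benzyl ethers intact, and all by-products are gases.

**Step 4**
Reactants: 5 2,3-bis(benzyloxy)benzoyl chloride; 6 16-hydroxyhexadecanoic acid
Product: 8 16-[2,3-bis(benzyloxy)benzoyloxy]hexadecanoic acid, via mixed anhydride 7 (not isolated)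
Conditions: 5 (2.3 equiv), pyridine/CH2Cl2, 0 °C; slow addition of 6 in THF/pyridine, then rt; then H2O/THF/pyridine, rt; 1 M HCl work-up
Reagents that add atoms: water, O
Why: In this Einhorn (pyridine) acylation the excess of 5 deliberately caps the carboxyl group as the mixed anhydride while the primary hydroxyl is esterified by the much more electrophilic acylpyridinium ion, slow addition of 6 keeps the hydroxyl from attacking the anhydride of a second molecule, and aqueous pyridine then hydrolyses the anhydride to free the chain acid (acid 4 is returned and can be recycled).

**Step 5**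
Reactants: 8 16-[2,3-bis(benzyloxy)benzoyloxy]hexadecanoic acid; 9 N-hydroxyphthalimide
Product: 10 1,3-dioxoisoindolin-2-yl 16-[2,3-bis(benzyloxy)benzoyloxy]hexadecanoate (head redox-active ester)
Conditions: DIC (1.1 equiv), DMAP (0.1 equiv), CH2Cl2, rt
Reagents that add atoms: none
Why: Steglich-type carbodiimide esterification of the only free carboxyl group with the acidic N–OH of 9 should give the redox-active ester without touching the aryl ester or the benzyl ethers.

**Step 6**
Reactants: 11 6-methylheptanoic acid; 9 N-hydroxyphthalimide
Product: 12 1,3-dioxoisoindolin-2-yl 6-methylheptanoate (tail redox-active ester)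
Conditions: DIC (1.1 equiv), DMAP (0.1 equiv), CH2Cl2, rt
Reagents that add atoms: none
Why: The same carbodiimide esterification applied to a simple branched fatty acid should be routine and is easily run on the scale needed to supply 12 in excess.

**Step 7**
Reactants: 10 head redox-active ester; 12 tail redox-active ester (3 equiv)
Product: 13 20-methylhenicosyl 2,3-bis(benzyloxy)benzoate
Conditions: NiCl2·6H2O (20 mol %), 2,2':6',2''-terpyridine (20 mol %), AgNO3 (0.3 equiv), NaI, NMP, (+)Mg/(−)RVC, undivided cell, constant current, rt; 1 M HCl work-up
Reagents that add atoms: none
Why: Cathodically reduced low-valent nickel passes an electron to each N-acyloxyphthalimide, each radical anion fragments to phthalimide anion, CO2 and a primary alkyl radical, nickel captures the two radicals in turn, and reductive elimination from the dialkylnickel species forms the C15–C16 sp3–sp3 bond. The closest known reaction type is the nickel-electrocatalytic doubly decarboxylative cross-coupling of two alkyl redox-active esters, the reductive counterpart of a mixed Kolbe electrolysis, which is established for joining two primary fatty-acid-derived chains. No ring is closed and no stereocentre is created. The step needs cross-coupling over homo-coupling: three equivalents of the cheap tail ester 12 bias the statistics towards 13, and the two homodimers, 2,11-dimethyldodecane (a C14 hydrocarbon) and the C30 bis(aryl ester), should differ clearly in polarity from the UV-active monoester 13. Both radicals are unhindered, primary and remote from any functional group, and the reductive medium should leave the benzyl aryl ethers and the benzoate ester alone, whereas an anodic Kolbe oxidation would endanger the electron-rich arene.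

**Step 8**
Reactants: 13 20-methylhenicosyl 2,3-bis(benzyloxy)benzoate
Product: 14 gentiside A (20-methylhenicosyl 2,3-dihydroxybenzoate)
Conditions: H2 (1 atm), 10% Pd/C, EtOAc/THF, rt
Reagents that add atoms: none
Why: Heterogeneous hydrogenolysis should cleave the two benzylic C–O bonds to give the catechol and toluene, while the ester C–O bond is not benzylic and the saturated chain holds nothing reducible.

**Compound list**
1 | 2,3-dihydroxybenzoic acid | O=C(O)c1cccc(O)c1O | starting material
2 | benzyl bromide | BrCc1ccccc1 | starting material
3 | benzyl 2,3-bis(benzyloxy)benzoate | O=C(OCc1ccccc1)c2cccc(OCc3ccccc3)c2OCc4ccccc4 | intermediate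
4 | 2,3-bis(benzyloxy)benzoic acid | O=C(O)c1cccc(OCc2ccccc2)c1OCc3ccccc3 | intermediate
5 | 2,3-bis(benzyloxy)benzoyl chloride | O=C(Cl)c1cccc(OCc2ccccc2)c1OCc3ccccc3 | intermediate
6 | 16-hydroxyhexadecanoic acid | OCCCCCCCCCCCCCCCC(=O)O | starting material
7 | 16-[2,3-bis(benzyloxy)benzoyloxy]hexadecanoic 2,3-bis(benzyloxy)benzoic anhydride (mixed anhydride) | O=C(CCCCCCCCCCCCCCCOC(=O)c1cccc(OCc2ccccc2)c1OCc3ccccc3)OC(=O)c4cccc(OCc5ccccc5)c4OCc6ccccc6 | intermediate
8 | 16-[2,3-bis(benzyloxy)benzoyloxy]hexadecanoic acid | O=C(O)CCCCCCCCCCCCCCCOC(=O)c1cccc(OCc2ccccc2)c1OCc3ccccc3 | intermediate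
9 | N-hydroxyphthalimide | ON1C(=O)c2ccccc2C1=O | starting material
10 | 1,3-dioxoisoindolin-2-yl 16-[2,3-bis(benzyloxy)benzoyloxy]hexadecanoate | O=C(CCCCCCCCCCCCCCCOC(=O)c1cccc(OCc2ccccc2)c1OCc3ccccc3)ON4C(=O)c5ccccc5C4=O | intermediate
11 | 6-methylheptanoic acid | CC(C)CCCCC(=O)O | starting material
12 | 1,3-dioxoisoindolin-2-yl 6-methylheptanoate | CC(C)CCCCC(=O)ON1C(=O)c2ccccc2C1=O | intermediate
13 | 20-methylhenicosyl 2,3-bis(benzyloxy)benzoate | CC(C)CCCCCCCCCCCCCCCCCCCOC(=O)c1cccc(OCc2ccccc2)c1OCc3ccccc3 | intermediate
14 | gentiside A (20-methylhenicosyl 2,3-dihydroxybenzoate) | CC(C)CCCCCCCCCCCCCCCCCCCOC(=O)c1cccc(O)c1O | target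

**Step count**
Total steps: 8. Longest linear sequence: 7 steps (steps 1, 2, 3, 4, 5, 7, 8, from 1 to 14); step 6 is the one-step side branch.

**Steps most likely to fail**

Step 7. Homo-coupling of either partner may outrun the cross-coupling, and the head radical may be reduced to the C15 alkyl ester (hydrodecarboxylation), a by-product close to 13 in polarity. The fallback sets out from 10 and replaces the radical–radical union by a nickel-catalysed decarboxylative Negishi-type alkyl–alkyl coupling, in which only the head fragment is a redox-active ester and the tail is a carbon nucleophile. 1-Bromo-5-methylhexane F1 (purchased) would be converted with magnesium in THF into 5-methylhexylmagnesium bromide F2, which with ZnCl2 (0.5 equiv) would give bis(5-methylhexyl)zinc F3. Treating 10 with F3 (2 equiv), NiCl2·glyme (20 mol %) and 4,4'-di-tert-butyl-2,2'-bipyridine (40 mol %) in THF/DMF at rt, followed by a dilute HCl work-up, should form the same C15–C16 bond. Esters and benzyl ethers are tolerated by dialkylzinc reagents. The fallback comes back to the route at 13.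

Step 4. The chain hydroxyl may attack the aliphatic carbonyl of the mixed anhydride of another molecule, so that the hydroxy acid esterifies itself to oligomers instead of being aroylated. The fallback sets out from 6 and masks the carboxyl group before the acylation. Carboxylate alkylation with allyl bromide and K2CO3 in DMF should give allyl 16-hydroxyhexadecanoate F4. Acylation of F4 with acid chloride 5 (pyridine, DMAP cat., CH2Cl2) should give allyl 16-[2,3-bis(benzyloxy)benzoyloxy]hexadecanoate F5. Palladium-catalysed allyl transfer to morpholine (Pd(PPh3)4, THF, rt) then removes the allyl ester without touching the benzyl ethers or the aryl ester. The fallback comes back to the route at 8.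

Step 8. The hydrogenolysis may stall through poisoning of the palladium surface by traces of iodide, silver or nickel carried over from the electrolysis, or through poor solubility of the waxy substrate. The fallback sets out from 13 and uses Lewis-acid dealkylation instead of hydrogen. BCl3 with pentamethylbenzene as benzyl-cation scavenger in CH2Cl2 at −78 °C, followed by a methanol/water quench, should cleave both benzyl ethers while leaving the alkyl benzoate intact. The fallback arrives directly at 14.

**Further compounds**
F1 | step 7 | 1-bromo-5-methylhexane (purchased) | CC(C)CCCCBr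
F2 | step 7 | 5-methylhexylmagnesium bromide | CC(C)CCCC[Mg]Br
F3 | step 7 | bis(5-methylhexyl)zinc | CC(C)CCCC[Zn]CCCCC(C)C
F4 | step 4 | allyl 16-hydroxyhexadecanoate | OCCCCCCCCCCCCCCCC(=O)OCC=C
F5 | step 4 | allyl 16-[2,3-bis(benzyloxy)benzoyloxy]hexadecanoate | C=CCOC(=O)CCCCCCCCCCCCCCCOC(=O)c1cccc(OCc2ccccc2)c1OCc3ccccc3
F0 | step 8 | none | none
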